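Remark on the structure: the target has no stereocentre and no stereogenic double bond. Locants used throughout are C1–C19 for the acyl chain (C1 = ester carbonyl, furan on C19) and C1'–C21' for the alkyl chain (C1' = OCH2, furan on C21').

## Structural features

The target (C48H68O4) is the ester of 19-(furan-2-yl)nonadeca-5,7-diynoic acid with 21-(furan-2-yl)henicosa-14,16-diyn-1-ol. Each chain holds one internal, unsymmetrical 1,3-diyne flanked by CH2 groups (C5≡C6–C7≡C8 and C14'≡C15'–C16'≡C17') and ends in a 2-monosubstituted furan. There are no rings other than the two furans and no stereocentres. The fragile groups are the furans (acid, electrophilic halogen, oxidants, anodic oxidation), the dialkyl diynes (base-induced propargylic isomerisation, polymerisation) and the single ester. The real difficulty is placing four contiguous sp carbons at a defined position in each of two different long chains without forming symmetric diynes, which in these waxy series are hard to separate. The key step exploits one feature: in each diyne the inner sp carbon on the furan side (C7 and C16') can be treated as a one-carbon insert between an acyl carbon (C8, C17') and an existing alkyne (C5≡C6, C14'≡C15'). With this choice each rigid alkyne also lies between the reacting carbon and the ester.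

## Logic of the disconnections

**27 to 25 (through 26).** The σ-bonds C6–C7 and C15'–C16' are cut, and with them the triple bonds C7≡C8 and C16'≡C17' are traced back to C=CBr2 units. In 25, C7 and C16' are CBr2 carbons double-bonded to C8 and C17', and C6 and C15' are still bonded to C8 and C17'. The reason is that both diynes then arise in one operation by 1,2-shift in two alkylidene carbenoids, with no sp–sp coupling and no symmetric dimer. The gain is that 25 contains only two isolated alkynes and can be assembled entirely by carbonyl chemistry. The demand is that halogen–lithium exchange and rearrangement must outrun any attack on the ester. For that reason the carbonyl-derived carbons were put on the furan side of each alkyne, so that both carbenoid carbons are held away from the ester by a linear C≡C unit.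

**25 to 24.** The double bonds C7=C8 and C16'=C17' are cut. C7 and C16' come from the one-carbon reagent CBr4, and 24 is a bis-ynone. The gain is two carbons removed and two ketones revealed. The demand is a two-fold Wittig-type dibromomethylenation of enolisable ynones that leaves the ester and furans untouched.

**24 to 16 and 22 (through 23).** The bond between alkyne carbon C6 and the acyl carbon (future C8) is cut. This separates the whole C12 furyl-alkanoyl arm from a terminal alkyne. The demand is an acylation of a terminal alkyne under conditions that tolerate the ester and the ynone already present in 16, which excludes organolithium reagents.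

**16 to 14 and 15.** The ester bond C1–O1' is cut. The ester is made at this point so that the two terminal alkynes of the central unit are acylated at different stages and never need to be differentiated. The demand is an esterification that does not add the alcohol to the ynone of 14.

**14 to 12 and 6 (through 13).** The bond between C15' and the acyl carbon (future C17') is cut. This gives a simple ω-alkynol and an N-methoxy-N-methyl amide. The demand is that the acetylide adds once while the alkoxide of the same molecule stays a spectator.

**6 to 4 (through 5), then to 1 and 2 (through 3).** The bond C17'–C18' and the bond from C21' to furan C2 are cut. Both are made from organometallic reagents and commercial electrophiles. The demand is selective displacement of bromide over chloride and a single addition to the carbamoyl chloride.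

**12 to 10 (through 11), then to 7 and 8 (through 9).** The triple bond is moved back from C14'≡C15' to C2'≡C3' and the bond C3'–C4' is cut. This reduces the C15 alkynol to two cheap commercial pieces. The demand is a clean contra-thermodynamic alkyne migration over twelve positions.

**22 to 20 (through 21), then to 17 and 18 (through 19).** The bond C8–C9 (carboxylation) and the bond from C19 to furan C2 are cut. The ring–chain bond is made by copper-catalysed coupling of a furyl Grignard reagent with a primary bromide. The demand is mono-alkylation of a symmetric dibromide.

## Other disconnections considered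

**Alternative 1:** Cut the ester bond C1–O1' and the central sp–sp bonds C6–C7 and C15'–C16'. The forward key step is a Cadiot–Chodkiewicz coupling (CuCl, amine, NH2OH·HCl) of a 1-bromoalkyne with a terminal alkyne in each half. This gives 19-(furan-2-yl)nonadeca-5,7-diynoic acid A1 and 21-(furan-2-yl)henicosa-14,16-diyn-1-ol A2, which are then esterified. This is the plan that comes to mind first; it is sound and its step count is close to that of the chosen route. It was not chosen for three reasons:
- Each half needs its own copper coupling.
- Halogen–copper exchange in such couplings can lead to symmetric diynes whose polarity is almost that of the cross product in these homologous series.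
- The bromoalkynes must be made with electrophilic bromine, which a furan in the same molecule would not be expected to tolerate, so the polarity of both couplings is fixed.

The chosen plan has no sp–sp coupling. Every fragment union is a polar reaction at a carbonyl group and cannot give a symmetric dimer, and both diynes appear in one operation.

**Alternative 2:** Cut the four C(sp)–C(sp3) bonds C4–C5, C8–C9, C13'–C14' and C17'–C18' and use a butadiyne linchpin. In the forward sense, Me3Si–C≡C–C≡C–SiMe3 is monolithiated and alkylated with 20 to give trimethyl[15-(furan-2-yl)pentadeca-1,3-diyn-1-yl]silane A3. Desilylation and a second alkylation follow, and the same is done for the other half. The chosen plan is preferred for three reasons: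
- Four SN2 alkylations of weakly nucleophilic diynyl anions with unactivated primary halides are needed.
- The desilylated intermediates are terminal 1,3-diynes, a class prone to polymerisation.
- The three-carbon electrophile on the acid side must carry a masked carboxyl group, since an ester would not survive a diynyllithium, which adds protecting-group steps.

**Alternative 3:** An electrochemical cut of a CH2–CH2 bond inside a long chain, for example C13–C14. The forward key step is a mixed Kolbe electrolysis of 7-(furan-2-yl)heptanoic acid A4 with the half-ester 14-methoxy-14-oxotetradeca-7,9-diynoic acid A5, to give methyl 19-(furan-2-yl)nonadeca-5,7-diynoate A6. The chosen plan is preferred for three reasons: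
- A 2-alkylfuran is oxidised at a lower anode potential than a carboxylate, so ring alkoxylation would be expected before decarboxylation.
- Mixed Kolbe coupling is statistical.
- The diyne of A5 would still have to be made by one of the other methods, so the real difficulty is left untouched.

Key step: step 11

## Route

Step 1
Reactants: 1 furan; 2 1-bromo-4-chlorobutane
Product: 4 2-(4-chlorobutyl)furan, via 2-furyllithium 3 (not isolated)
Conditions: 1 (1.3 equiv), n-BuLi (1.1 equiv), THF, −78 → 0 °C; then 2 (1.0 equiv), 0 °C → rt
Reagents that add atoms: none
Why: α-Lithiation of furan followed by SN2 alkylation; the primary bromide is displaced much faster than the chloride, so the chloride is kept for the next step.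

Step 2
Reactants: 4 2-(4-chlorobutyl)furan
Product: 6 5-(furan-2-yl)-N-methoxy-N-methylpentanamide, via alkylmagnesium chloride 5 (not isolated)
Conditions: Mg, cat. BrCH2CH2Br, THF, reflux; then added to ClC(O)N(OMe)Me (1.5 equiv), THF, −78 → 0 °C; aq. NH4Cl
Reagents that add atoms: N-methoxy-N-methylcarbamoyl chloride, CON(C)C(Cl)=O
Why: Grignard formation and acylation by the carbamoyl chloride; inverse addition at low temperature keeps the product amide away from excess Grignard reagent, and the furan is inert to both stages.

Step 3
Reactants: 7 prop-2-yn-1-ol; 8 1-bromododecane
Product: 10 pentadec-2-yn-1-ol, via dilithiated prop-2-yn-1-ol 9 (not isolated)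
Conditions: n-BuLi (2.1 equiv), THF–DMPU, −78 → −20 °C; then 8, −20 °C → rt; H2O
Reagents that add atoms: none
Why: Alkylation of the alkoxide/acetylide dianion, which reacts at the more nucleophilic acetylide carbon with the primary bromide.

Step 4
Reactants: 10 pentadec-2-yn-1-ol
Product: 12 pentadec-14-yn-1-ol, via disodium alkynolate 11 (not isolated)
Conditions: NaH (5 equiv), H2N(CH2)3NH2, 70 °C; then H2O, 0 °C
Reagents that add atoms: none
Why: Alkyne zipper isomerisation; repeated propargyl/allenyl proton transfers move the triple bond along the chain, and irreversible formation of the terminal acetylide drives it to C14.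

Step 5
Reactants: 12 pentadec-14-yn-1-ol; 6 5-(furan-2-yl)-N-methoxy-N-methylpentanamide
Product: 14 20-(furan-2-yl)-1-hydroxyicos-14-yn-16-one, via dilithium alkynolate 13 (not isolated)
Conditions: n-BuLi (2.05 equiv), THF, −78 → −20 °C; then 6 (1.0 equiv), −78 → 0 °C; poured into cold 0.5 M HCl
Reagents that add atoms: none
Why: Acetylide addition to an N-methoxy-N-methyl amide stops at the chelated tetrahedral intermediate, so only the ynone forms; the alkoxide is a spectator, and the acidic quench protonates the released MeNHOMe before it can add to the ynone.

Step 6
Reactants: 14 20-(furan-2-yl)-1-hydroxyicos-14-yn-16-one; 15 hex-5-ynoic acid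
Product: 16 20-(furan-2-yl)-16-oxoicos-14-yn-1-yl hex-5-ynoate
Conditions: EDC·HCl (1.3 equiv), DMAP (0.05 equiv), CH2Cl2, 0 °C → rt
Reagents that add atoms: none
Why: Steglich-type carbodiimide esterification of a primary alcohol; the β-alkyl internal ynone is a poor acceptor for the alcohol at 0 °C with little DMAP, and the terminal alkyne of 15 is untouched.

Step 7
Reactants: 17 2-bromofuran; 18 1,11-dibromoundecane
Product: 20 2-(11-bromoundecyl)furan, via 2-furylmagnesium bromide 19 (not isolated)
Conditions: 17, Mg, LiCl, THF, 0 °C → rt; then added slowly to 18 (3 equiv), Li2CuCl4 (3 mol%), THF–NMP, 0 °C → rt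
Reagents that add atoms: none
Why: Magnesium insertion into the C–Br bond of 17 followed by copper-catalysed Grignard–alkyl bromide coupling (Kochi type); excess dibromide and inverse addition favour mono-substitution, and the weakly basic Grignard–copper system does not dehydrobrominate the surplus 18, which is recovered.

Step 8
Reactants: 20 2-(11-bromoundecyl)furan
Product: 22 12-(furan-2-yl)dodecanoic acid, via alkylmagnesium bromide 21 (not isolated)
Conditions: Mg, THF, 45 °C; then CO2 (g), −20 °C → rt; cold 1 M HCl to pH 3
Reagents that add atoms: carbon dioxide, O=C=O
Why: Grignard carboxylation adds the carbon that becomes C8; the 2-alkylfuran tolerates the brief cold dilute-acid work-up.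

Step 9
Reactants: 22 12-(furan-2-yl)dodecanoic acid; 16 20-(furan-2-yl)-16-oxoicos-14-yn-1-yl hex-5-ynoate
Product: 24 20-(furan-2-yl)-16-oxoicos-14-yn-1-yl 18-(furan-2-yl)-7-oxooctadec-5-ynoate, via 12-(furan-2-yl)dodecanoyl chloride 23 (not isolated)
Conditions: 22, Me2C=C(Cl)NMe2 (1.1 equiv), CH2Cl2, 0 °C → rt; then 16 (1.0 equiv), PdCl2(PPh3)2 (2 mol%), CuI (4 mol%), Et3N (1.5 equiv), THF, rt, degassed
Reagents that add atoms: none
Why: Acyl Sonogashira coupling (acid chloride with a terminal alkyne through a copper acetylide and an acylpalladium species); the acid chloride is made under neutral conditions to spare the furan, and the ester and ynone of 16 are not touched because no strongly nucleophilic organometallic is present.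

Step 10
Reactants: 24 20-(furan-2-yl)-16-oxoicos-14-yn-1-yl 18-(furan-2-yl)-7-oxooctadec-5-ynoate
Product: 25 16-(dibromomethylidene)-20-(furan-2-yl)icos-14-yn-1-yl 7-(dibromomethylidene)-18-(furan-2-yl)octadec-5-ynoate
Conditions: CBr4 (5 equiv), PPh3 (10 equiv), CH2Cl2, 0 °C (ylide preformed); then 24, 0 °C → rt
Reagents that add atoms: carbon tetrabromide, BrC(Br)(Br)Br
Why: Ramirez dibromoolefination (the first stage of the Corey–Fuchs sequence), a Wittig-type reaction known for alkynyl ketones; preforming the ylide leaves no free PPh3 to add to the ynones, and the ester is not olefinated.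

Step 11
Reactants: 25 16-(dibromomethylidene)-20-(furan-2-yl)icos-14-yn-1-yl 7-(dibromomethylidene)-18-(furan-2-yl)octadec-5-ynoate
Product: 27 21-(furan-2-yl)henicosa-14,16-diyn-1-yl 19-(furan-2-yl)nonadeca-5,7-diynoate (CNP0308591.0), via dilithio bis(carbenoid) 26 (not isolated)
Conditions: n-BuLi (2.2 equiv, slow addition), hexanes–toluene 3:1, −78 °C; then −78 → −30 °C; aq. NH4Cl
Reagents that add atoms: none
Why: Fritsch–Buttenberg–Wiechell rearrangement, run twice in one flask: Br–Li exchange at each CBr2 group gives the α-bromovinyllithium carbenoids of 26, and on warming each loses LiBr while a substituent on the neighbouring carbon shifts 1,2 to the carbenoid carbon, which creates the C6–C7 and C15'–C16' bonds and the C7≡C8 and C16'≡C17' triple bonds. The closest known reaction type is the n-BuLi-induced rearrangement of 2-alkyl-2-alkynyl-1,1-dibromoalkenes to 1,3-diynes in hydrocarbon solvent, which is also known in two-fold form. No ring is closed and no stereocentre is formed. Either 1,2-shift (alkynyl or alkyl) leads to the same diyne, and the sp-hybridised alkynyl carbon is the better migrating group, so no regiochemical question arises. The selectivity the step needs is exchange and rearrangement ahead of attack on the ester: exchange at a gem-dibromoalkene is far faster than carbonyl addition by aggregated n-BuLi in hexanes at −78 °C, the reagent is added slowly and not in excess, and the species that rearranges is a lithium carbenoid and not a free carbene, so C–H insertion is not expected. The substrate secures the rest: both carbenoid carbons (future C7 and C16') are separated from the ester by a linear alkyne unit, so no Parham-type intramolecular acylation is geometrically possible, and the furan C5–H and propargylic C–H bonds are not metalated by n-BuLi under these non-coordinating conditions.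

## Compound list

1 | furan | c1ccoc1 | starting material
2 | 1-bromo-4-chlorobutane | ClCCCCBr | starting material
3 | 2-furyllithium | [Li]c1ccco1 | intermediate
4 | 2-(4-chlorobutyl)furan | ClCCCCc1ccco1 | intermediate
5 | [4-(furan-2-yl)butyl]magnesium chloride | Cl[Mg]CCCCc1ccco1 | intermediate
6 | 5-(furan-2-yl)-N-methoxy-N-methylpentanamide | CON(C)C(=O)CCCCc1ccco1 | intermediate
7 | prop-2-yn-1-ol | OCC#C | starting material
8 | 1-bromododecane | CCCCCCCCCCCCBr | starting material
9 | dilithium salt of prop-2-yn-1-ol (O,C-dilithiated) | [Li]OCC#C[Li] | intermediate
10 | pentadec-2-yn-1-ol | OCC#CCCCCCCCCCCCC | intermediate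
11 | disodium salt of pentadec-14-yn-1-ol (alkoxide and acetylide) | [Na]OCCCCCCCCCCCCCC#C[Na] | intermediate
12 | pentadec-14-yn-1-ol | OCCCCCCCCCCCCCC#C | intermediate
13 | dilithium salt of pentadec-14-yn-1-ol (alkoxide and acetylide) | [Li]OCCCCCCCCCCCCCC#C[Li] | intermediate
14 | 20-(furan-2-yl)-1-hydroxyicos-14-yn-16-one | OCCCCCCCCCCCCCC#CC(=O)CCCCc1ccco1 | intermediate
15 | hex-5-ynoic acid | OC(=O)CCCC#C | starting material
16 | 20-(furan-2-yl)-16-oxoicos-14-yn-1-yl hex-5-ynoate | C#CCCCC(=O)OCCCCCCCCCCCCCC#CC(=O)CCCCc1ccco1 | intermediate
17 | 2-bromofuran | Brc1ccco1 | starting material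
18 | 1,11-dibromoundecane | BrCCCCCCCCCCCBr | starting material
19 | 2-furylmagnesium bromide | Br[Mg]c1ccco1 | intermediate
20 | 2-(11-bromoundecyl)furan | BrCCCCCCCCCCCc1ccco1 | intermediate
21 | [11-(furan-2-yl)undecyl]magnesium bromide | Br[Mg]CCCCCCCCCCCc1ccco1 | intermediate
22 | 12-(furan-2-yl)dodecanoic acid | OC(=O)CCCCCCCCCCCc1ccco1 | intermediate
23 | 12-(furan-2-yl)dodecanoyl chloride | ClC(=O)CCCCCCCCCCCc1ccco1 | intermediate
24 | 20-(furan-2-yl)-16-oxoicos-14-yn-1-yl 18-(furan-2-yl)-7-oxooctadec-5-ynoate | O=C(CCCC#CC(=O)CCCCCCCCCCCc1ccco1)OCCCCCCCCCCCCCC#CC(=O)CCCCc1ccco1 | intermediate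
25 | 16-(dibromomethylidene)-20-(furan-2-yl)icos-14-yn-1-yl 7-(dibromomethylidene)-18-(furan-2-yl)octadec-5-ynoate | O=C(CCCC#CC(=C(Br)Br)CCCCCCCCCCCc1ccco1)OCCCCCCCCCCCCCC#CC(=C(Br)Br)CCCCc1ccco1 | intermediate
26 | 16-[bromo(lithio)methylidene]-20-(furan-2-yl)icos-14-yn-1-yl 7-[bromo(lithio)methylidene]-18-(furan-2-yl)octadec-5-ynoate | O=C(CCCC#CC(=C([Li])Br)CCCCCCCCCCCc1ccco1)OCCCCCCCCCCCCCC#CC(=C([Li])Br)CCCCc1ccco1 | intermediate
27 | 21-(furan-2-yl)henicosa-14,16-diyn-1-yl 19-(furan-2-yl)nonadeca-5,7-diynoate (CNP0308591.0) | O=C(CCCC#CC#CCCCCCCCCCCCc1ccco1)OCCCCCCCCCCCCCC#CC#CCCCCc1ccco1 | target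

## Step count and least certain steps

Total step count: 11. Longest linear sequence: 7 steps (steps 3, 4, 5, 6, 9, 10, 11; the sequence 1, 2, 5, 6, 9, 10, 11 is equally long).

**Step 11 (key step).** The most likely failure is carbonyl addition of n-BuLi, or of a carbenoid of another molecule, to the ester before exchange and rearrangement are complete. Protonation of a carbenoid before it rearranges would leave a monobromoalkene at one of the two sites. The fallback gives up the rearrangement and builds the diynes by copper coupling; it sets out from 20, 15, 4 and 12 and comes back at 27.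
- 20 with LiC≡CH·H2N(CH2)2NH2 in DMSO should give 2-(tridec-12-yn-1-yl)furan F1.
- 15 with NBS and catalytic AgNO3 in acetone should give 6-bromohex-5-ynoic acid F2.
- Cadiot–Chodkiewicz coupling of F1 with F2 (CuCl, NH2OH·HCl, n-BuNH2, MeOH–H2O, 0 °C) should give 19-(furan-2-yl)nonadeca-5,7-diynoic acid F3 (the structure of A1).
- 4 with the same acetylide reagent should give 2-(hex-5-yn-1-yl)furan F4.
- 12 with NBS/AgNO3 should give 15-bromopentadec-14-yn-1-ol F5.
- Coupling of F4 with F5 should give 21-(furan-2-yl)henicosa-14,16-diyn-1-ol F6 (the structure of A2).
- Carbodiimide esterification of F3 with F6 (EDC·HCl, DMAP) should give 27.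

In this fallback only the furan-free partners are brominated.

**Step 10.** The risk is incomplete two-fold olefination, with enolisation of the α-CH2 ketones by the basic ylide or phosphine-induced isomerisation of an ynone, leaving mixtures of mono- and bis-olefinated material. The fallback installs the two dibromoolefins one at a time; it sets out from 16 and comes back at 25.
- Ramirez olefination of the single ketone of 16 should give 16-(dibromomethylidene)-20-(furan-2-yl)icos-14-yn-1-yl hex-5-ynoate F7.
- Palladium-free acylation of its terminal alkyne with 23 (CuI, Et3N), which leaves the vinylic C–Br bonds alone, should give 16-(dibromomethylidene)-20-(furan-2-yl)icos-14-yn-1-yl 18-(furan-2-yl)-7-oxooctadec-5-ynoate F8.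
- A second Ramirez olefination of F8 should give 25.

**Step 9.** The risk is dehydrochlorination of the enolisable acid chloride to a ketene by Et3N, faster than transmetalation, together with oxidative homocoupling of the terminal alkyne, so that acylation stays incomplete. The fallback forms this ynone before the ester, by carbonyl addition; it sets out from 22 and 15 and comes back at 24.
- 22 with MeNHOMe·HCl and EDC·HCl should give 12-(furan-2-yl)-N-methoxy-N-methyldodecanamide F9.
- 15 with two equivalents of LDA in THF–DMPU should give lithium 6-lithiohex-5-ynoate F10.
- Addition of F10 to F9 and acidic work-up should give 18-(furan-2-yl)-7-oxooctadec-5-ynoic acid F11.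
- Esterification of F11 with 14 (EDC·HCl, DMAP, 0 °C) should give 24.

**Step 2.** The risk is a second addition of the Grignard reagent to the amide just formed, which after work-up would appear as a symmetric ketone. The fallback separates carbon–carbon bond formation from amide formation; it sets out from 5 (made from 4 as in step 2) and comes back at 6.
- 5 with CO2 and acidic work-up should give 5-(furan-2-yl)pentanoic acid F12.
- F12 with MeNHOMe·HCl, EDC·HCl and i-Pr2NEt should give 6.

**Step 7.** The risk is sluggish copper-catalysed coupling of the heteroaryl Grignard reagent, with oxidative homocoupling of the furyl groups and a second substitution at the remaining bromide competing, so that mono-alkylation stays low. The fallback moves the bond formation away from the furan ring to the C15–C16 bond of the acyl chain and replaces steps 7 and 8; it sets out from 5 (made from 4 as in step 2) and comes back at 22.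
- Commercial 8-bromooctanoic acid with t-BuMgCl (1.0 equiv) in THF at −20 °C should give chloromagnesium 8-bromooctanoate F13.
- Coupling of 5 with F13 (Li2CuCl4 3 mol%, THF, −10 °C → rt), an alkyl Grignard–alkyl bromide coupling of the Kochi type, and work-up with cold 1 M HCl should give 22.

## Further compounds

F1 | step 11 | 2-(tridec-12-yn-1-yl)furan | C#CCCCCCCCCCCCc1ccco1
F2 | step 11 | 6-bromohex-5-ynoic acid | OC(=O)CCCC#CBr
F3 | step 11 | 19-(furan-2-yl)nonadeca-5,7-diynoic acid | OC(=O)CCCC#CC#CCCCCCCCCCCCc1ccco1
F4 | step 11 | 2-(hex-5-yn-1-yl)furan | C#CCCCCc1ccco1
F5 | step 11 | 15-bromopentadec-14-yn-1-ol | OCCCCCCCCCCCCCC#CBr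
F6 | step 11 | 21-(furan-2-yl)henicosa-14,16-diyn-1-ol | OCCCCCCCCCCCCCC#CC#CCCCCc1ccco1
F7 | step 10 | 16-(dibromomethylidene)-20-(furan-2-yl)icos-14-yn-1-yl hex-5-ynoate | C#CCCCC(=O)OCCCCCCCCCCCCCC#CC(=C(Br)Br)CCCCc1ccco1
F8 | step 10 | 16-(dibromomethylidene)-20-(furan-2-yl)icos-14-yn-1-yl 18-(furan-2-yl)-7-oxooctadec-5-ynoate | O=C(CCCC#CC(=O)CCCCCCCCCCCc1ccco1)OCCCCCCCCCCCCCC#CC(=C(Br)Br)CCCCc1ccco1
F9 | step 9 | 12-(furan-2-yl)-N-methoxy-N-methyldodecanamide | CON(C)C(=O)CCCCCCCCCCCc1ccco1
F10 | step 9 | lithium 6-lithiohex-5-ynoate | [Li]OC(=O)CCCC#C[Li]
F11 | step 9 | 18-(furan-2-yl)-7-oxooctadec-5-ynoic acid | OC(=O)CCCC#CC(=O)CCCCCCCCCCCc1ccco1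
F12 | step 2 | 5-(furan-2-yl)pentanoic acid | OC(=O)CCCCc1ccco1
F13 | step 7 | chloromagnesium 8-bromooctanoate | BrCCCCCCCC(=O)O[Mg]Cl
A1 | alternative 1 | 19-(furan-2-yl)nonadeca-5,7-diynoic acid | OC(=O)CCCC#CC#CCCCCCCCCCCCc1ccco1
A2 | alternative 1 | 21-(furan-2-yl)henicosa-14,16-diyn-1-ol | OCCCCCCCCCCCCCC#CC#CCCCCc1ccco1
A3 | alternative 2 | trimethyl[15-(furan-2-yl)pentadeca-1,3-diyn-1-yl]silane | C[Si](C)(C)C#CC#CCCCCCCCCCCCc1ccco1
A4 | alternative 3 | 7-(furan-2-yl)heptanoic acid | OC(=O)CCCCCCc1ccco1
A5 | alternative 3 | 14-methoxy-14-oxotetradeca-7,9-diynoic acid | OC(=O)CCCCCC#CC#CCCCC(=O)OC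
A6 | alternative 3 | methyl 19-(furan-2-yl)nonadeca-5,7-diynoate | COC(=O)CCCC#CC#CCCCCCCCCCCCc1ccco1
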